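**Strategy.** Both pyranone rings (ring C of each flavanone half; flavanone numbering, doubly primed locants for the 4-hydroxyphenyl half) are traced back to β-lactones. A 3,3'-linked bis(oxetan-2-one) already holds O1–C2–C3–C4 and O1''–C2''–C3''–C4'' with all four stereocentres, and each phloroglucinol ring A is added as 3,5-bis(benzyloxy)benzyne. In one operation the aryne inserts into both acyl–oxygen bonds, joining O1 to C8a and C4 to C4a, so the four-membered rings become six-membered chroman-4-ones with retention. The step exploits the ortho O1/C4 substitution of ring A and the C5 oxygen, which steers the aryne. The bis-lactone comes from an auxiliary-controlled anti-aldol (trans lactone) and a cinchona-catalysed ketene–aldehyde cycloaddition (cis lactone).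

Key step: step 9

Remark: 3,5-bis(benzyloxy)phenol is taken as commercially available, and the 4-(4-alkoxyphenyl) β-lactones are assumed to be isolable if kept below 25 °C and away from acid (base-washed silica).

Step 1
Reactants: 1 3,5-bis(benzyloxy)phenol
Product: 2 2-bromo-3,5-bis(benzyloxy)phenol
Conditions: NBS, CH2Cl2, −78 → −20 °C
Reagents that add atoms: N-bromosuccinimide, O=C1CCC(=O)N1Br
Why: Electrophilic aromatic bromination: with one equivalent of NBS at low temperature the ring should be attacked at C2, ortho to the free hydroxyl and less hindered than C4 between the two benzyloxy groups.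

Step 2
Reactants: 2 2-bromo-3,5-bis(benzyloxy)phenol
Product: 5 3,5-bis(benzyloxy)-2-(trimethylsilyl)phenyl trifluoromethanesulfonate, via aryl trimethylsilyl ether 3 (not isolated), via lithium 2-silylphenoxide 4 (not isolated)
Conditions: HMDS, THF, 70 °C; evaporate; n-BuLi, THF, −100 °C; Tf2O, −100 → −78 °C
Reagents that add atoms: hexamethyldisilazane, C[Si](C)(C)N[Si](C)(C)C; trifluoromethanesulfonic anhydride, O=S(=O)(OS(=O)(=O)C(F)(F)F)C(F)(F)F
Why: O-Silylation, bromine–lithium exchange and anionic 1,3-silyl shift from oxygen to carbon (retro-Brook rearrangement) should give the 2-silylphenoxide, whose triflation is the standard entry to a Kobayashi-type aryne precursor; at −100 °C the exchange should outrun attack on the benzyl ethers.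

Step 3
Reactants: 6 (R)-4-benzyloxazolidin-2-one; 7 pent-4-enoyl chloride
Product: 8 (R)-4-benzyl-3-(pent-4-enoyl)oxazolidin-2-one
Conditions: n-BuLi, THF, −78 °C; then 7, −78 → 0 °C
Reagents that add atoms: none
Why: N-Acylation of the lithiated oxazolidinone by the five-carbon acid chloride installs the (R)-configured Evans auxiliary that controls the next step and places the future allyl group on the α-carbon.

Step 4
Reactants: 8 (R)-4-benzyl-3-(pent-4-enoyl)oxazolidin-2-one; 9 4-methoxybenzaldehyde
Product: 11 (R)-4-benzyl-3-[(2S,3R)-2-allyl-3-hydroxy-3-(4-methoxyphenyl)propanoyl]oxazolidin-2-one, via O-trimethylsilyl aldol adduct 10 (not isolated)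
Conditions: MgCl2 (10 mol %), Et3N, TMSCl, EtOAc, 23 °C; then citric acid, MeOH, 0 °C
Reagents that add atoms: none
Why: MgCl2-catalysed anti-selective Evans aldol reaction by soft enolisation with silyl trapping: the chelated Z-enolate of the (R)-imide should be attacked by the non-enolisable aldehyde through a boat transition state on the face away from the benzyl group, which sets the future flavanone C3 as S and the carbinol carbon, the future C2, as R (anti).

Step 5
Reactants: 11 (R)-4-benzyl-3-[(2S,3R)-2-allyl-3-hydroxy-3-(4-methoxyphenyl)propanoyl]oxazolidin-2-one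
Product: 12 (2S,3R)-2-allyl-3-hydroxy-3-(4-methoxyphenyl)propanoic acid
Conditions: LiOH, H2O2, THF/H2O (3:1), 0 °C; Na2SO3; then 1 M HCl to pH 3
Reagents that add atoms: hydrogen peroxide, OO
Why: Hydroperoxide-mediated hydrolysis of the Evans imide: LiOOH should attack the exocyclic carbonyl selectively at 0 °C and release the auxiliary without retro-aldol cleavage or epimerisation at the α-carbon.

Step 6
Reactants: 12 (2S,3R)-2-allyl-3-hydroxy-3-(4-methoxyphenyl)propanoic acid
Product: 13 (3S,4R)-3-allyl-4-(4-methoxyphenyl)oxetan-2-one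
Conditions: PhSO2Cl, pyridine, 0 → 4 °C
Reagents that add atoms: none
Why: β-Lactonisation by carboxyl activation (mixed carboxylic–sulfonic anhydride): the hydroxyl attacks the activated acyl carbon, no bond to C2 or C3 is broken, and the anti acid should therefore give the trans lactone with both centres retained.

Step 7
Reactants: 13 (3S,4R)-3-allyl-4-(4-methoxyphenyl)oxetan-2-one
Product: 15 2-[(2R,3S)-2-(4-methoxyphenyl)-4-oxooxetan-3-yl]acetic acid, via lactone aldehyde 14 (not isolated)
Conditions: O3, CH2Cl2, −78 °C; PPh3, −78 → 23 °C; then NaClO2, NaH2PO4, 2-methyl-2-butene, t-BuOH/H2O, 0 °C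
Reagents that add atoms: ozone, [O-][O+]=O; sodium chlorite, [Na+].[O-]Cl=O
Why: Ozonolysis of the terminal alkene with reductive work-up followed by Pinnick oxidation in phosphate buffer should turn the allyl group into the acetic acid side chain, while the lactone and the electron-rich arene should survive the short, cold, near-neutral treatment.

Step 8
Reactants: 15 2-[(2R,3S)-2-(4-methoxyphenyl)-4-oxooxetan-3-yl]acetic acid; 16 4-(benzyloxy)benzaldehyde
Product: 19 (3S,4R)-3-[(2R,3R)-2-[4-(benzyloxy)phenyl]-4-oxooxetan-3-yl]-4-(4-methoxyphenyl)oxetan-2-one, via acid chloride 17 (not isolated), via ketene 18 (not isolated)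
Conditions: 1-chloro-N,N,2-trimethylprop-1-en-1-amine, CH2Cl2, 0 °C; then 16, O-trimethylsilylquinine (15 mol %), LiClO4, i-Pr2NEt, CH2Cl2/Et2O (2:1), −78 → −40 °C
Reagents that add atoms: none
Why: Acyl halide–aldehyde cyclocondensation (nucleophile-catalysed ketene–aldehyde [2+2], Wynberg type): the acid chloride formed under neutral conditions gives ketene 18, whose quinine-derived ammonium enolate should add to the LiClO4-activated aldehyde through a closed transition state that delivers the cis lactone, the catalyst fixing C3'' as R and with it C2'' as R.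

Step 9
Reactants: 19 (3S,4R)-3-[(2R,3R)-2-[4-(benzyloxy)phenyl]-4-oxooxetan-3-yl]-4-(4-methoxyphenyl)oxetan-2-one; 5 3,5-bis(benzyloxy)-2-(trimethylsilyl)phenyl trifluoromethanesulfonate
Product: 23 (2R,3S)-5,7-bis(benzyloxy)-3-[(2R,3R)-5,7-bis(benzyloxy)-2-[4-(benzyloxy)phenyl]-4-oxochroman-3-yl]-2-(4-methoxyphenyl)chroman-4-one, via aryne 20 (not isolated), via flavanone–lactone 21 (not isolated), via lactone–flavanone 22 (not isolated)
Conditions: 5 (3 equiv), CsF (6 equiv), MeCN/toluene (1:3), 23 °C
Reagents that add atoms: none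
Why: Proposed new method: fluoride is expected to convert 5 into 3,5-bis(benzyloxy)benzyne 20; a lactone ring oxygen of 19 adds to the aryne carbon remote from the 3-benzyloxy group (future C8a or C8a''), the aryl anion so formed (future C4a or C4a'') adds to the adjacent lactone carbonyl, and collapse of the fused oxetane-type adduct cleaves the old acyl–oxygen bond, a net σ-insertion that turns each oxetan-2-one into a chroman-4-one; a fluoride-relayed course through the acyl fluoride and the C2 alkoxide would converge on the same product. The closest known reaction types are the aryne insertion into the C–O bond of carboxylic acids that gives 2-hydroxyaryl ketones, the two-atom ring expansion of β-lactams and cyclic ureas by aryne insertion into N–C(=O) bonds, and the acyl-alkylation of arynes by β-keto esters. Each ring C is closed not by a direct cyclisation but by 4-exo-trig addition of the aryl anion to the lactone carbonyl followed by fragmentation of the shared O–C4 bond (ring expansion from four to six atoms), twice in one flask via 21 or 22. No stereocentre is created: C2, C3, C3'' and C2'' are carried over from 19 with retention, because the O1–C2, C2–C3 and C3–C4 bonds of each half stay intact, so the trans lactone should give the trans-2,3 ring and the cis lactone the cis-2'',3'' ring. The step needs the aryne regiochemistry that places C4 ortho and O1 meta to the first benzyloxy group, secured by the inductive polarisation of a 3-alkoxyaryne as with 3-methoxybenzyne, and it needs attack at the ring oxygen to outrun α-deprotonation with E1cB opening and benzylic ionisation, which the release of β-lactone strain, the low fluoride concentration in the toluene-rich medium and the excess of 5 are meant to secure.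

Step 10
Reactants: 23 (2R,3S)-5,7-bis(benzyloxy)-3-[(2R,3R)-5,7-bis(benzyloxy)-2-[4-(benzyloxy)phenyl]-4-oxochroman-3-yl]-2-(4-methoxyphenyl)chroman-4-one
Product: 24 sikokianin B, (2R,3S)-5,7-dihydroxy-3-[(2R,3R)-5,7-dihydroxy-2-(4-hydroxyphenyl)-4-oxochroman-3-yl]-2-(4-methoxyphenyl)chroman-4-one
Conditions: H2 (1 atm), Pd/C, EtOAc/MeOH (4:1), 23 °C
Reagents that add atoms: none
Why: Catalytic hydrogenolysis should cleave the five benzyl ethers under neutral conditions that leave the methyl ether, both ketones and the epimerisable cis-configured ring untouched.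

**Compound list**

1 | 3,5-bis(benzyloxy)phenol | Oc1cc(OCc2ccccc2)cc(OCc2ccccc2)c1 | starting material
2 | 2-bromo-3,5-bis(benzyloxy)phenol | Oc1cc(OCc2ccccc2)cc(OCc2ccccc2)c1Br | intermediate
3 | [3,5-bis(benzyloxy)-2-bromophenoxy]trimethylsilane | C[Si](C)(C)Oc1cc(OCc2ccccc2)cc(OCc2ccccc2)c1Br | intermediate
4 | lithium 3,5-bis(benzyloxy)-2-(trimethylsilyl)phenoxide | [Li+].[O-]c1cc(OCc2ccccc2)cc(OCc2ccccc2)c1[Si](C)(C)C | intermediate
5 | 3,5-bis(benzyloxy)-2-(trimethylsilyl)phenyl trifluoromethanesulfonate | C[Si](C)(C)c1c(OCc2ccccc2)cc(OCc2ccccc2)cc1OS(=O)(=O)C(F)(F)F | intermediate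
6 | (R)-4-benzyloxazolidin-2-one | O=C1OC[C@@H](Cc2ccccc2)N1 | starting material
7 | pent-4-enoyl chloride | C=CCCC(=O)Cl | starting material
8 | (R)-4-benzyl-3-(pent-4-enoyl)oxazolidin-2-one | O=C1OC[C@@H](Cc2ccccc2)N1C(=O)CCC=C | intermediate
9 | 4-methoxybenzaldehyde | COc1ccc(C=O)cc1 | starting material
10 | (R)-4-benzyl-3-[(2S,3R)-2-allyl-3-(4-methoxyphenyl)-3-(trimethylsilyloxy)propanoyl]oxazolidin-2-one | O=C1OC[C@@H](Cc2ccccc2)N1C(=O)[C@@H](CC=C)[C@@H](O[Si](C)(C)C)c1ccc(OC)cc1 | intermediate
11 | (R)-4-benzyl-3-[(2S,3R)-2-allyl-3-hydroxy-3-(4-methoxyphenyl)propanoyl]oxazolidin-2-one | O=C1OC[C@@H](Cc2ccccc2)N1C(=O)[C@@H](CC=C)[C@@H](O)c1ccc(OC)cc1 | intermediate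
12 | (2S,3R)-2-allyl-3-hydroxy-3-(4-methoxyphenyl)propanoic acid | OC(=O)[C@@H](CC=C)[C@@H](O)c1ccc(OC)cc1 | intermediate
13 | (3S,4R)-3-allyl-4-(4-methoxyphenyl)oxetan-2-one (trans) | COc1ccc([C@@H]2OC(=O)[C@H]2CC=C)cc1 | intermediate
14 | 2-[(2R,3S)-2-(4-methoxyphenyl)-4-oxooxetan-3-yl]acetaldehyde | COc1ccc([C@@H]2OC(=O)[C@H]2CC=O)cc1 | intermediate
15 | 2-[(2R,3S)-2-(4-methoxyphenyl)-4-oxooxetan-3-yl]acetic acid | COc1ccc([C@@H]2OC(=O)[C@H]2CC(=O)O)cc1 | intermediate
16 | 4-(benzyloxy)benzaldehyde | O=Cc1ccc(OCc2ccccc2)cc1 | starting material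
17 | 2-[(2R,3S)-2-(4-methoxyphenyl)-4-oxooxetan-3-yl]acetyl chloride | COc1ccc([C@@H]2OC(=O)[C@H]2CC(=O)Cl)cc1 | intermediate
18 | (3S,4R)-4-(4-methoxyphenyl)-3-(2-oxoethenyl)oxetan-2-one (ketene) | COc1ccc([C@@H]2OC(=O)[C@H]2C=C=O)cc1 | intermediate
19 | (3S,4R)-3-[(2R,3R)-2-[4-(benzyloxy)phenyl]-4-oxooxetan-3-yl]-4-(4-methoxyphenyl)oxetan-2-one (trans lactone linked at C3 to cis lactone) | COc1ccc([C@@H]2OC(=O)[C@H]2[C@H]2C(=O)O[C@H]2c2ccc(OCc3ccccc3)cc2)cc1 | intermediate
20 | 3,5-bis(benzyloxy)benzyne (1,2-didehydro-3,5-bis(benzyloxy)benzene) | C1(OCc2ccccc2)=CC(OCc2ccccc2)=CC#C1 | intermediate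
21 | (2R,3S)-5,7-bis(benzyloxy)-3-[(2R,3R)-2-[4-(benzyloxy)phenyl]-4-oxooxetan-3-yl]-2-(4-methoxyphenyl)chroman-4-one | COc1ccc([C@@H]2Oc3cc(OCc4ccccc4)cc(OCc4ccccc4)c3C(=O)[C@H]2[C@H]2C(=O)O[C@H]2c2ccc(OCc3ccccc3)cc2)cc1 | intermediate
22 | (3S,4R)-3-[(2R,3R)-5,7-bis(benzyloxy)-2-[4-(benzyloxy)phenyl]-4-oxochroman-3-yl]-4-(4-methoxyphenyl)oxetan-2-one | COc1ccc([C@@H]2OC(=O)[C@H]2[C@H]2C(=O)c3c(OCc4ccccc4)cc(OCc4ccccc4)cc3O[C@H]2c2ccc(OCc3ccccc3)cc2)cc1 | intermediate
23 | (2R,3S)-5,7-bis(benzyloxy)-3-[(2R,3R)-5,7-bis(benzyloxy)-2-[4-(benzyloxy)phenyl]-4-oxochroman-3-yl]-2-(4-methoxyphenyl)chroman-4-one | COc1ccc([C@@H]2Oc3cc(OCc4ccccc4)cc(OCc4ccccc4)c3C(=O)[C@H]2[C@H]2C(=O)c3c(OCc4ccccc4)cc(OCc4ccccc4)cc3O[C@H]2c2ccc(OCc3ccccc3)cc2)cc1 | intermediate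
24 | sikokianin B, (2R,3S)-5,7-dihydroxy-3-[(2R,3R)-5,7-dihydroxy-2-(4-hydroxyphenyl)-4-oxochroman-3-yl]-2-(4-methoxyphenyl)chroman-4-one | COc1ccc([C@@H]2Oc3cc(O)cc(O)c3C(=O)[C@H]2[C@H]2C(=O)c3c(O)cc(O)cc3O[C@H]2c2ccc(O)cc2)cc1 | target

**Step count and risks**

Total step count: 10. Longest linear sequence: 8 steps (steps 3 to 10, from 6 and 7 to 24); the aryne precursor 5 is made in 2 steps and joins at step 9.

The three steps most likely to fail are steps 9, 8 and 6.

Step 9. The lactone ring oxygen may prove too weak a nucleophile, so that the aryne is lost to fluoride, solvent or oligomerisation. Capture of the aryne by the carbonyl oxygen instead would lead through benzylic ionisation and loss of configuration at C2 or C2''. Fluoride may also open the lactones by α-deprotonation and E1cB elimination, or epimerise C3''. The fallback sets out from 19 and returns to 23 by known reactions that also keep the O1–C2 and O1''–C2'' bonds. 1,3-Bis(benzyloxy)-5-fluorobenzene F1 (from commercial 5-fluororesorcinol, BnBr, K2CO3) would be lithiated between fluorine and a benzyloxy group (n-BuLi, THF, −78 °C). The aryllithium would be added to both lactone carbonyls of 19 at −78 °C (acyl substitution of a β-lactone by an organolithium) to give the bis(β-hydroxy 2-fluoroaryl ketone) F2. Intramolecular SNAr displacement of each fluoride, activated by the ortho ketone, by the neighbouring secondary alkoxide (K2CO3, DMF, 50 °C) would then close both rings C with retention at C2 and C2'' and give 23.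

Step 8. The resident p-methoxybenzylic lactone may ionise under the Lewis-acidic, chloride-containing conditions, and the catalyst may be mismatched with the neighbouring C3 stereocentre, eroding facial and cis selectivity. The fallback changes the order of events; it sets out from 13 and returns at 21. Lactone 13 would first be ring-expanded with 5 and CsF (conditions of step 9) to 3-allylflavanone F3. Ozonolysis would give aldehyde F4 and Pinnick oxidation acid F5. Conversion into acid chloride F6 and ketene F7, then cycloaddition with 16 under the conditions of step 8, now on a robust flavanone, would deliver 21. This intermediate of step 9 is carried to 23 by the second insertion.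

Step 6. Carboxyl activation of 12 may be outrun by ionisation of the p-methoxybenzylic C–O bond (O-sulfonylation, decarboxylative elimination to the styrene). The fallback closes the lactone by thiophilic activation instead; it sets out from 11 and returns at 13. Aldol adduct 11 would be converted with LiSEt (THF, 0 °C) into S-ethyl thioester F8 with release of the auxiliary. F8 would be cyclised with AgO2CCF3 and Na2HPO4 in MeCN (thiophilic lactonisation of a β-hydroxy thioester, retention at both centres; the silver salt is preferred to a mercury salt because it should spare the terminal alkene from intramolecular alkoxymetalation) to give 13.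

Further compounds
F1 | step 9 | 1,3-bis(benzyloxy)-5-fluorobenzene | Fc1cc(OCc2ccccc2)cc(OCc2ccccc2)c1
F2 | step 9 | (2S,3R)-1,4-bis[2,4-bis(benzyloxy)-6-fluorophenyl]-2-[(R)-hydroxy(4-methoxyphenyl)methyl]-3-[(R)-[4-(benzyloxy)phenyl](hydroxy)methyl]butane-1,4-dione | COc1ccc([C@H](O)[C@@H](C(=O)c2c(F)cc(OCc3ccccc3)cc2OCc2ccccc2)[C@@H](C(=O)c2c(F)cc(OCc3ccccc3)cc2OCc2ccccc2)[C@@H](O)c2ccc(OCc3ccccc3)cc2)cc1
F3 | step 8 | (2R,3S)-3-allyl-5,7-bis(benzyloxy)-2-(4-methoxyphenyl)chroman-4-one | COc1ccc([C@@H]2Oc3cc(OCc4ccccc4)cc(OCc4ccccc4)c3C(=O)[C@H]2CC=C)cc1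
F4 | step 8 | 2-[(2R,3S)-5,7-bis(benzyloxy)-2-(4-methoxyphenyl)-4-oxochroman-3-yl]acetaldehyde | COc1ccc([C@@H]2Oc3cc(OCc4ccccc4)cc(OCc4ccccc4)c3C(=O)[C@H]2CC=O)cc1
F5 | step 8 | 2-[(2R,3S)-5,7-bis(benzyloxy)-2-(4-methoxyphenyl)-4-oxochroman-3-yl]acetic acid | COc1ccc([C@@H]2Oc3cc(OCc4ccccc4)cc(OCc4ccccc4)c3C(=O)[C@H]2CC(=O)O)cc1
F6 | step 8 | 2-[(2R,3S)-5,7-bis(benzyloxy)-2-(4-methoxyphenyl)-4-oxochroman-3-yl]acetyl chloride | COc1ccc([C@@H]2Oc3cc(OCc4ccccc4)cc(OCc4ccccc4)c3C(=O)[C@H]2CC(=O)Cl)cc1
F7 | step 8 | (2R,3S)-5,7-bis(benzyloxy)-2-(4-methoxyphenyl)-3-(2-oxoethenyl)chroman-4-one | COc1ccc([C@@H]2Oc3cc(OCc4ccccc4)cc(OCc4ccccc4)c3C(=O)[C@H]2C=C=O)cc1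
F8 | step 6 | S-ethyl (2S,3R)-2-allyl-3-hydroxy-3-(4-methoxyphenyl)propanethioate | CCSC(=O)[C@@H](CC=C)[C@@H](O)c1ccc(OC)cc1
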